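Wednesday's run starts with E ahead, Z at 28.4% against E at 33.4% after 2.00 h, and ends with Z at 61.5% against E at 2.5% after 40.0 h. I take the level case, Z = E, a ratio of 1, as the zero of my scale and ask how far from it the flask stands at each asked time. The readings look like kinetic against thermodynamic control, with E ahead first and Z later.

| flask | D | X | remark | time |
|---|---|---|---|---|
| Thursday's | 0.016 M | 0.0076 M | run made earlier |  |
| Wednesday's | 0.016 M | 0.030 M | run made earlier |  |
| Saturday's | 0.0080 M | 0.0152 M | run made earlier |  |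
| flask | 0.016 M | 0.0152 M |  | 50 h |

| run | time / h | Z / % | E / % |
|---|---|---|---|
| Thursday's | 2.00 | 11.1 | 13.2 |
| Thursday's | 6.00 | 18.4 | 7.2 |
| Thursday's | 12.0 | 24.2 | 4.0 |
| Thursday's | 15.0 | 24.9 | 2.7 |
| Thursday's | 25.0 | 26.8 | 1.8 |
| Thursday's | 30.0 | 28.1 | 1.0 |
| Thursday's | 40.0 | 29.3 | 1.2 |
| Wednesday's | 2.00 | 28.4 | 33.4 |
| Wednesday's | 6.00 | 44.7 | 14.6 |
| Wednesday's | 12.0 | 53.1 | 6.1 |
| Wednesday's | 15.0 | 54.7 | 4.6 |
| Wednesday's | 25.0 | 58.3 | 1.9 |
| Wednesday's | 30.0 | 59.6 | 2.0 |
| Wednesday's | 40.0 | 61.5 | 2.5 |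
| Saturday's | 8.00 | 42.1 | 11.7 |
| Saturday's | 15.0 | 51.6 | 5.2 |
| Saturday's | 25.0 | 56.2 | 1.9 |
| Saturday's | 30.0 | 58.3 | 2.2 |
| Saturday's | 40.0 | 60.3 | 2.6 |

(each reading ± 0.5 percentage points)

- the earlier runs were read with a standard deviation of 0.5 percentage points
- steps that have been proposed: D + X <-> E; D + X <-> Z; E <-> G

1. ratio of Z to E at 1.5 min
2. ratio of Z to E at 50 h
3. which of Z and E there is more of at 50 h

At 2.00 h the ratio of Z to E reads 0.841 in Thursday's run and 0.850 in Wednesday's, with X charged at 0.0076 M and 0.030 M. I would take that as the early answer, but by 6.00 h Wednesday's E reads 14.6% against Z at 44.7%, so the ratio climbs with time; I read these as upper values and place the flask at 1.5 min below them, under the zero.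

Late on, a single ratio is worth little, since Thursday's E reads 1.0% at 30.0 h with a scatter of 0.5 percentage points. So I pool: the sum of Z over the sum of E across the 9 readings from 25.0 h on is 25.6, which I call the late ratio L.

But L mixes charges. Thursday's readings alone give 21.0 and Wednesday's 28.0. Each rests on 3 small readings of E, so I trust no trend with X, and the flask's X lies between those charges.

A second doubt is that Z still climbs in Wednesday's run. At its pace from 25.0 h to 40.0 h, I reckon 2.1 points more on 61.5% by 50 h, so I keep L for the flask at 50 h.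

The forecast gives 0.55 at 1.5 min and 25 at 50 h, with Z ahead, on the ground that “Z creeps upward as E reverts through D + X”. My L of 25.6 stands above the forecast's 25.

The flask gives 0.415 at 1.5 min and 29.5 at 50 h, with Z at 54.8% against E at 1.86%.

    D + X ⇌ E (K = 76.1 /M, k = 0.00910 /M/s)
    D + X ⇌ Z (K = 7500 /M, k = 0.00375 /M/s)
    E ⇌ G (K = 12.0, k = 5.63 × 10⁻⁵ /s)

In the flask, Z and E stand level at 2.55 h, each at 21.3%, and the ratio at 50 h is 1.15 times L. A neighbour charged with 0.0061 M of X ends with Z at 23.9%, so L puts its E at 0.934%, and that neighbour holds 0.760%.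

The runs are simulated on assumed constants; the scatter is artificial.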